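Everything rests on cutting the dihydrofuran ring at O1–C2 and C2–C3. Within that ring C2 is bonded only to O1 and C3 and carries the catechol aryl group, so the whole carbon can come from the benzylic carbon of a chiral sulfonium ylide, while O1, ring B (the benzo ring) and the ester-bearing C3 come from an ortho-quinone methide. One operation joins the two aryl fragments, closes the five-membered ring and sets C2 and C3 (2S,3S, trans). The methide precursor is a racemic α-bromo arylacetate with a silyl-masked phenol as fluoride trigger, a benzyl ether at O7 and a dioxolane-masked C4 aldehyde. The danshensu ester is attached afterwards by olefination; all benzyl groups fall last.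

Key step: step 9

Assumption (chemistry; benzofuran numbering O1, C2, C3, C3a, C4–C7, C7a): the thiolanium benzylide is taken to add to the methide carbon with the face it uses towards aldehydes. The (2R,5R)-thiolane gives (S,S)-stilbene oxide, and because at C2 the aryl group outranks C3 (in the oxirane the ring carbon outranks phenyl) the same spatial course reads 2R. The (2S,5S)-thiolane, made from (2R,5R)-hexane-2,5-diol, is therefore the antipode used for 2S; if the first run shows the opposite sense, the (2S,5S)-diol enters step 6 and nothing else changes.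

Step 1
Reactants: 1 4-(benzyloxy)-3-hydroxybenzaldehyde
Product: 2 4-(benzyloxy)-2-bromo-3-hydroxybenzaldehyde
Conditions: Br2, NaOAc, Fe powder (cat.), AcOH, rt
Reagents that add atoms: bromine, BrBr
Why: Electrophilic aromatic bromination directed by the free phenol should go to the ortho position between hydroxyl and formyl group, as isovanillin does under the same buffered conditions, while NaOAc takes up HBr so that the benzyl ether survives.

Step 2
Reactants: 2 4-(benzyloxy)-2-bromo-3-hydroxybenzaldehyde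
Product: 3 6-(benzyloxy)-2-bromo-3-(1,3-dioxolan-2-yl)phenol
Conditions: HOCH2CH2OH, p-TsOH·H2O (cat.), toluene, reflux, Dean–Stark
Reagents that add atoms: ethylene glycol, OCCO
Why: Acid-catalysed acetalisation with azeotropic removal of water masks the aldehyde, which the zinc enolate, the amide base and above all the sulfonium ylide would otherwise attack.

Step 3
Reactants: 3 6-(benzyloxy)-2-bromo-3-(1,3-dioxolan-2-yl)phenol
Product: 4 [6-(benzyloxy)-2-bromo-3-(1,3-dioxolan-2-yl)phenoxy](tert-butyl)dimethylsilane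
Conditions: TBSCl, imidazole, DMF, rt to 40 °C
Reagents that add atoms: tert-butyldimethylsilyl chloride, CC(C)(C)[Si](C)(C)Cl
Why: Imidazole-promoted O-silylation of the phenol installs the fluoride-labile trigger, and a silyl chloride is used instead of a silyl triflate because the latter could open the dioxolane.

Step 4
Reactants: 4 [6-(benzyloxy)-2-bromo-3-(1,3-dioxolan-2-yl)phenoxy](tert-butyl)dimethylsilane
Product: 5 methyl 2-[3-(benzyloxy)-2-(tert-butyldimethylsilyloxy)-6-(1,3-dioxolan-2-yl)phenyl]acetate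
Conditions: BrZnCH2CO2Me (from BrCH2CO2Me, Zn dust, Me3SiCl cat., THF), Pd(dba)2 (5 mol %), QPhos (5 mol %), THF, 65 °C
Reagents that add atoms: Reformatsky reagent bromo(2-methoxy-2-oxoethyl)zinc, COC(=O)C[Zn]Br (made in the flask from methyl bromoacetate, COC(=O)CBr, and zinc)
Why: Palladium-catalysed Negishi-type coupling of the aryl bromide with a Reformatsky reagent (α-arylation of a zinc ester enolate) runs under neutral conditions that spare the aryl silyl ether and the acetal, and the bulky electron-rich ferrocenyl phosphine is chosen for a bromide with two ortho substituents.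

Step 5
Reactants: 5 methyl 2-[3-(benzyloxy)-2-(tert-butyldimethylsilyloxy)-6-(1,3-dioxolan-2-yl)phenyl]acetate
Product: 7 methyl (±)-2-bromo-2-[3-(benzyloxy)-2-(tert-butyldimethylsilyloxy)-6-(1,3-dioxolan-2-yl)phenyl]acetate, via silyl ketene acetal 6 (not isolated)
Conditions: LiN(SiMe3)2, Me3SiCl, THF, −78 °C; then NBS, −78 to 0 °C
Reagents that add atoms: N-bromosuccinimide, O=C1CCC(=O)N1Br
Why: Enolisation with immediate O-silylation and electrophilic bromination of the silyl ketene acetal by NBS should give the monobromide without proton exchange between product and enolate and without migration of the phenol silyl group to the enolate, and the new center is left racemic because it becomes trigonal in step 9.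

Step 6
Reactants: 8 (2R,5R)-hexane-2,5-diol
Product: 9 (2R,5R)-hexane-2,5-diyl dimethanesulfonate
Conditions: MsCl, Et3N, CH2Cl2, 0 °C
Reagents that add atoms: methanesulfonyl chloride, CS(=O)(=O)Cl
Why: O-Sulfonylation of both secondary alcohols breaks no bond to carbon, so the bis-electrophile keeps the (2R,5R) configuration.

Step 7
Reactants: 9 (2R,5R)-hexane-2,5-diyl dimethanesulfonate
Product: 10 (2S,5S)-2,5-dimethylthiolane
Conditions: Na2S·9H2O, DMSO, rt
Reagents that add atoms: sodium sulfide, [Na+].[Na+].[S-2]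
Why: Double SN2 displacement by sulfide, the second one a 5-exo-tet ring closure, inverts both centers and should give the twofold-symmetric (2S,5S)-thiolane.

Step 8
Reactants: 10 (2S,5S)-2,5-dimethylthiolane; 11 3,4-bis(benzyloxy)benzyl chloride
Product: 12 (2S,5S)-1-[3,4-bis(benzyloxy)benzyl]-2,5-dimethylthiolanium tetrafluoroborate
Conditions: AgBF4, CH2Cl2, 0 °C to rt, dark
Reagents that add atoms: silver tetrafluoroborate, [Ag+].F[B-](F)(F)F
Why: Silver-assisted S-alkylation of the sulfide by the electron-rich benzyl chloride gives the sulfonium salt with a non-nucleophilic counter-ion so that the alkylation cannot revert, and the twofold axis of the thiolane makes both sulfur lone pairs equivalent, hence one salt only.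

Step 9
Reactants: 7 methyl (±)-2-bromo-2-[3-(benzyloxy)-2-(tert-butyldimethylsilyloxy)-6-(1,3-dioxolan-2-yl)phenyl]acetate; 12 (2S,5S)-1-[3,4-bis(benzyloxy)benzyl]-2,5-dimethylthiolanium tetrafluoroborate
Product: 16 methyl (2S,3S)-7-(benzyloxy)-2-[3,4-bis(benzyloxy)phenyl]-4-(1,3-dioxolan-2-yl)-2,3-dihydrobenzofuran-3-carboxylate, via sulfonium benzylide 13 (not isolated), via o-quinone methide 14 (not isolated), via sulfonium phenoxide betaine 15 (not isolated)
Conditions: Cs2CO3, CsF, 18-crown-6, MeCN–CH2Cl2, −30 to 0 °C (12 and Cs2CO3 first, then 7 and CsF)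
Reagents that add atoms: none
Why: Carbonate deprotonates the benzylic position of 12 to ylide 13, fluoride removes the silyl group of 7 and the phenoxide expels bromide by 1,4-elimination to give the ester-substituted methide 14, conjugate addition of the ylide carbon to the exocyclic methide carbon forms C2–C3 and restores the aromaticity of ring B, and the phenoxide of betaine 15 then displaces the thiolane at C2 with inversion to form O1–C2. The closest known reactions are the formal [4+1] annulation of in situ generated o-quinone methides with sulfonium ylides to trans-2,3-dihydrobenzofurans, the fluoride-triggered release of o-quinone methides from o-silyloxybenzyl bromides, and benzylidene transfer from chiral thiolanium salts to aldehydes. The dihydrofuran ring closes by 5-exo-tet substitution at the benzylic carbon. C2 is set under reagent control: the ylide turns its aryl group away from the thiolane ring, the methyl group cis to the ylide carbon shields one face, and the addition is irreversible because it rearomatises ring B, so the (2S,5S)-thiolane should lead to 2S after the inverting ring closure. C3 is set under thermodynamic control, since it is the acidic benzylic α-carbon of the ester and should equilibrate under carbonate to the trans (3S) isomer with ester and aryl group on opposite faces. The step needs conjugate addition to outrun direct alkylation of the ylide by the bromide and loss of the sulfide by elimination, which the fast fluoride trigger, the strongly electrophilic ester-substituted methide and the low temperature should secure, while the dioxolane keeps the ylide from epoxidising the aldehyde and all other phenols are benzyl ethers inert to fluoride.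

Step 10
Reactants: 16 methyl (2S,3S)-7-(benzyloxy)-2-[3,4-bis(benzyloxy)phenyl]-4-(1,3-dioxolan-2-yl)-2,3-dihydrobenzofuran-3-carboxylate
Product: 17 methyl (2S,3S)-7-(benzyloxy)-2-[3,4-bis(benzyloxy)phenyl]-4-formyl-2,3-dihydrobenzofuran-3-carboxylate
Conditions: p-TsOH·H2O (cat.), acetone–H2O, rt
Reagents that add atoms: water, O
Why: Acid-catalysed acetal hydrolysis frees the aldehyde while the methyl ester, the benzyl ethers and the two stereocenters, which are labile only to base, should stay untouched.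

Step 11
Reactants: 18 (R)-3-(3,4-dihydroxyphenyl)lactic acid (danshensu)
Product: 19 benzyl (R)-3-[3,4-bis(benzyloxy)phenyl]-2-hydroxypropanoate
Conditions: BnBr (3.3 equiv), K2CO3, DMF, rt, argon
Reagents that add atoms: benzyl bromide, BrCc1ccccc1
Why: Williamson-type O-alkylation with carbonate benzylates the two phenols and the carboxylate but not the far less acidic secondary alcohol, and no bond to the stereocenter is touched.

Step 12
Reactants: 19 benzyl (R)-3-[3,4-bis(benzyloxy)phenyl]-2-hydroxypropanoate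
Product: 20 benzyl (R)-3-[3,4-bis(benzyloxy)phenyl]-2-{[2-(diethoxyphosphoryl)acetyl]oxy}propanoate
Conditions: (EtO)2P(O)CH2CO2H, DCC, DMAP (cat.), CH2Cl2, 0 °C to rt
Reagents that add atoms: diethylphosphonoacetic acid, CCOP(=O)(CC(=O)O)OCC
Why: Steglich esterification acylates the secondary alcohol with retention because the C–O bond at the stereocenter is not broken.

Step 13
Reactants: 17 methyl (2S,3S)-7-(benzyloxy)-2-[3,4-bis(benzyloxy)phenyl]-4-formyl-2,3-dihydrobenzofuran-3-carboxylate; 20 benzyl (R)-3-[3,4-bis(benzyloxy)phenyl]-2-{[2-(diethoxyphosphoryl)acetyl]oxy}propanoate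
Product: 21 methyl (2S,3S)-7-(benzyloxy)-4-[(E)-3-{[(2R)-1-(benzyloxy)-3-[3,4-bis(benzyloxy)phenyl]-1-oxopropan-2-yl]oxy}-3-oxoprop-1-en-1-yl]-2-[3,4-bis(benzyloxy)phenyl]-2,3-dihydrobenzofuran-3-carboxylate
Conditions: LiCl, iPr2NEt, MeCN, rt
Reagents that add atoms: none
Why: Horner–Wadsworth–Emmons olefination under Masamune–Roush conditions should give the E-cinnamate, and the lithium-assisted weak amine base is chosen so that neither C3 nor the lactate center is deprotonated.

Step 14
Reactants: 21 methyl (2S,3S)-7-(benzyloxy)-4-[(E)-3-{[(2R)-1-(benzyloxy)-3-[3,4-bis(benzyloxy)phenyl]-1-oxopropan-2-yl]oxy}-3-oxoprop-1-en-1-yl]-2-[3,4-bis(benzyloxy)phenyl]-2,3-dihydrobenzofuran-3-carboxylate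
Product: 22 monomethyl lithospermate
Conditions: BCl3 (1 M in CH2Cl2), C6HMe5, CH2Cl2, −78 to −20 °C; then aqueous NaHCO3, acidify to pH 3
Reagents that add atoms: none
Why: Lewis-acid debenzylation with BCl3 and pentamethylbenzene as non-basic benzyl cation scavenger should cleave the five aryl benzyl ethers and the benzyl ester at low temperature without touching the alkene, the methyl ester or the cinnamate ester, and the phenols stay as electron-poor boron esters until the quench, which disfavours ionisation at C2.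

Compound list
1 | 4-(benzyloxy)-3-hydroxybenzaldehyde | O=Cc1ccc(OCc2ccccc2)c(O)c1 | starting material
2 | 4-(benzyloxy)-2-bromo-3-hydroxybenzaldehyde | O=Cc1ccc(OCc2ccccc2)c(O)c1Br | intermediate
3 | 6-(benzyloxy)-2-bromo-3-(1,3-dioxolan-2-yl)phenol | Oc1c(Br)c(C2OCCO2)ccc1OCc1ccccc1 | intermediate
4 | [6-(benzyloxy)-2-bromo-3-(1,3-dioxolan-2-yl)phenoxy](tert-butyl)dimethylsilane | CC(C)(C)[Si](C)(C)Oc1c(Br)c(C2OCCO2)ccc1OCc1ccccc1 | intermediate
5 | methyl 2-[3-(benzyloxy)-2-(tert-butyldimethylsilyloxy)-6-(1,3-dioxolan-2-yl)phenyl]acetate | COC(=O)Cc1c(C2OCCO2)ccc(OCc2ccccc2)c1O[Si](C)(C)C(C)(C)C | intermediate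
6 | tert-butyl{6-(benzyloxy)-3-(1,3-dioxolan-2-yl)-2-[2-methoxy-2-(trimethylsilyloxy)ethenyl]phenoxy}dimethylsilane (silyl ketene acetal, alkene geometry not defined) | COC(O[Si](C)(C)C)=Cc1c(C2OCCO2)ccc(OCc2ccccc2)c1O[Si](C)(C)C(C)(C)C | intermediate (not isolated)
7 | methyl (±)-2-bromo-2-[3-(benzyloxy)-2-(tert-butyldimethylsilyloxy)-6-(1,3-dioxolan-2-yl)phenyl]acetate | COC(=O)C(Br)c1c(C2OCCO2)ccc(OCc2ccccc2)c1O[Si](C)(C)C(C)(C)C | intermediate
8 | (2R,5R)-hexane-2,5-diol | C[C@@H](O)CC[C@@H](C)O | starting material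
9 | (2R,5R)-hexane-2,5-diyl dimethanesulfonate | C[C@@H](OS(C)(=O)=O)CC[C@@H](C)OS(C)(=O)=O | intermediate
10 | (2S,5S)-2,5-dimethylthiolane | C[C@H]1CC[C@H](C)S1 | intermediate
11 | 3,4-bis(benzyloxy)benzyl chloride [1,2-bis(benzyloxy)-4-(chloromethyl)benzene] | ClCc1ccc(OCc2ccccc2)c(OCc2ccccc2)c1 | starting material
12 | (2S,5S)-1-[3,4-bis(benzyloxy)benzyl]-2,5-dimethylthiolanium tetrafluoroborate | C[C@H]1CC[C@H](C)[S+]1Cc1ccc(OCc2ccccc2)c(OCc2ccccc2)c1.F[B-](F)(F)F | intermediate
13 | (2S,5S)-2,5-dimethylthiolanium 3,4-bis(benzyloxy)benzylide (sulfonium ylide, carbanion on the benzylic carbon) | C[C@H]1CC[C@H](C)[S+]1[CH-]c1ccc(OCc2ccccc2)c(OCc2ccccc2)c1 | intermediate (not isolated)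
14 | methyl 2-[5-(benzyloxy)-2-(1,3-dioxolan-2-yl)-6-oxocyclohexa-2,4-dien-1-ylidene]acetate (o-quinone methide, alkene geometry not defined) | COC(=O)C=C1C(=O)C(OCc2ccccc2)=CC=C1C3OCCO3 | intermediate (not isolated)
15 | 6-(benzyloxy)-2-{(2R)-2-[3,4-bis(benzyloxy)phenyl]-2-[(2S,5S)-2,5-dimethylthiolan-1-ium-1-yl]-1-(methoxycarbonyl)ethyl}-3-(1,3-dioxolan-2-yl)phenolate (betaine, ester-bearing carbon not yet fixed) | COC(=O)C(c1c(C2OCCO2)ccc(OCc2ccccc2)c1[O-])[C@@H]([S+]1[C@@H](C)CC[C@@H]1C)c1ccc(OCc2ccccc2)c(OCc2ccccc2)c1 | intermediate (not isolated)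
16 | methyl (2S,3S)-7-(benzyloxy)-2-[3,4-bis(benzyloxy)phenyl]-4-(1,3-dioxolan-2-yl)-2,3-dihydrobenzofuran-3-carboxylate | COC(=O)[C@H]1c2c(C3OCCO3)ccc(OCc3ccccc3)c2O[C@@H]1c1ccc(OCc2ccccc2)c(OCc2ccccc2)c1 | intermediate
17 | methyl (2S,3S)-7-(benzyloxy)-2-[3,4-bis(benzyloxy)phenyl]-4-formyl-2,3-dihydrobenzofuran-3-carboxylate | COC(=O)[C@H]1c2c(C=O)ccc(OCc3ccccc3)c2O[C@@H]1c1ccc(OCc2ccccc2)c(OCc2ccccc2)c1 | intermediate
18 | (R)-3-(3,4-dihydroxyphenyl)lactic acid (danshensu) | O[C@H](Cc1ccc(O)c(O)c1)C(=O)O | starting material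
19 | benzyl (R)-3-[3,4-bis(benzyloxy)phenyl]-2-hydroxypropanoate | O[C@H](Cc1ccc(OCc2ccccc2)c(OCc2ccccc2)c1)C(=O)OCc1ccccc1 | intermediate
20 | benzyl (R)-3-[3,4-bis(benzyloxy)phenyl]-2-{[2-(diethoxyphosphoryl)acetyl]oxy}propanoate | CCOP(=O)(CC(=O)O[C@H](Cc1ccc(OCc2ccccc2)c(OCc2ccccc2)c1)C(=O)OCc1ccccc1)OCC | intermediate
21 | methyl (2S,3S)-7-(benzyloxy)-4-[(E)-3-{[(2R)-1-(benzyloxy)-3-[3,4-bis(benzyloxy)phenyl]-1-oxopropan-2-yl]oxy}-3-oxoprop-1-en-1-yl]-2-[3,4-bis(benzyloxy)phenyl]-2,3-dihydrobenzofuran-3-carboxylate | COC(=O)[C@H]1c2c(/C=C/C(=O)O[C@H](Cc3ccc(OCc4ccccc4)c(OCc4ccccc4)c3)C(=O)OCc3ccccc3)ccc(OCc3ccccc3)c2O[C@@H]1c1ccc(OCc2ccccc2)c(OCc2ccccc2)c1 | intermediate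
22 | monomethyl lithospermate, (2R)-3-(3,4-dihydroxyphenyl)-2-{[(E)-3-[(2S,3S)-2-(3,4-dihydroxyphenyl)-7-hydroxy-3-(methoxycarbonyl)-2,3-dihydrobenzofuran-4-yl]prop-2-enoyl]oxy}propanoic acid | COC(=O)[C@H]1c2c(/C=C/C(=O)O[C@H](Cc3ccc(O)c(O)c3)C(=O)O)ccc(O)c2O[C@@H]1c1ccc(O)c(O)c1 | target

Total step count: 14. Longest linear sequence: 9 steps (steps 1–5, 9, 10, 13, 14).

Steps most likely to fail

Step 9. The ylide carbon may discriminate poorly between its two faces at the methide carbon, or the betaine may lose the sulfide by elimination so that an open α-aryl cinnamate recloses without stereocontrol; the methide may also oligomerise before it is trapped. The fallback sets out from 5 (with 11) and comes back at 16, using enantioselective carbene C–H insertion. Fluoride desilylation of 5 with O-benzylation by 11 in the same flask (CsF, DMF) should give methyl 2-[3-(benzyloxy)-2-{[3,4-bis(benzyloxy)benzyl]oxy}-6-(1,3-dioxolan-2-yl)phenyl]acetate F1. Regitz diazo transfer (4-acetamidobenzenesulfonyl azide, DBU, MeCN) should give methyl 2-diazo-2-[3-(benzyloxy)-2-{[3,4-bis(benzyloxy)benzyl]oxy}-6-(1,3-dioxolan-2-yl)phenyl]acetate F2. Intramolecular insertion of the rhodium carbene into the benzylic ether C–H bond with the chiral dirhodium carboxylate Rh2(PTTL)4 (its handedness selected for 2S; toluene, −60 °C), a known route to cis-2-aryl-2,3-dihydrobenzofuran-3-carboxylates, should give methyl (2S,3R)-7-(benzyloxy)-2-[3,4-bis(benzyloxy)phenyl]-4-(1,3-dioxolan-2-yl)-2,3-dihydrobenzofuran-3-carboxylate F3. Epimerisation of C3 with NaOMe in MeOH then gives the trans ester 16.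

Step 4. Oxidative addition and transmetalation at a bromide flanked by a silyloxy group and a dioxolane may be so slow that reduction of the C–Br bond and decay of the zinc enolate take over. The fallback sets out from 4 and comes back at 7, bypassing 5 and step 5. Bromine–magnesium exchange (iPrMgCl·LiCl, THF, 0 °C) and acylation with excess dimethyl oxalate at −78 °C should give methyl 2-[3-(benzyloxy)-2-(tert-butyldimethylsilyloxy)-6-(1,3-dioxolan-2-yl)phenyl]-2-oxoacetate F4. Ketone-selective reduction (NaBH4, THF–MeOH, −40 °C) should give methyl (±)-2-[3-(benzyloxy)-2-(tert-butyldimethylsilyloxy)-6-(1,3-dioxolan-2-yl)phenyl]-2-hydroxyacetate F5. Appel bromination (CBr4, PPh3, CH2Cl2, 0 °C) then gives 7.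

Step 14. The Lewis acid may ionise the benzylic C2–O1 bond of the electron-rich 2-aryl dihydrofuran, with loss of configuration at C2 or ring opening, and the benzyl ester may cleave more slowly than the ethers so that partly protected material remains. The fallback sets out from 16 and 19 and comes back at 22, removing all benzyl groups by hydrogenolysis before the alkene exists. Hydrogenolysis of 16 (H2, Pd/C, EtOAc–MeOH, rt; the acetal shields the formyl carbon from reduction) should give methyl (2S,3S)-2-(3,4-dihydroxyphenyl)-4-(1,3-dioxolan-2-yl)-7-hydroxy-2,3-dihydrobenzofuran-3-carboxylate F6. Aqueous acid (p-TsOH, acetone–H2O) should give methyl (2S,3S)-2-(3,4-dihydroxyphenyl)-4-formyl-7-hydroxy-2,3-dihydrobenzofuran-3-carboxylate F7. In parallel, 19 opens Meldrum's acid (toluene, 100 °C) to 3-{[(2R)-1-(benzyloxy)-3-[3,4-bis(benzyloxy)phenyl]-1-oxopropan-2-yl]oxy}-3-oxopropanoic acid F8. Hydrogenolysis (H2, Pd/C, EtOAc) gives (2R)-2-[(carboxyacetyl)oxy]-3-(3,4-dihydroxyphenyl)propanoic acid F9. Knoevenagel–Doebner condensation of F7 with F9 (pyridine, β-alanine cat., 40 °C, argon), the usual way to caffeic esters from unprotected hydroxybenzaldehydes, then gives 22 directly.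

Further compounds
F1 | step 9 | methyl 2-[3-(benzyloxy)-2-{[3,4-bis(benzyloxy)benzyl]oxy}-6-(1,3-dioxolan-2-yl)phenyl]acetate | COC(=O)Cc1c(C2OCCO2)ccc(OCc2ccccc2)c1OCc1ccc(OCc2ccccc2)c(OCc2ccccc2)c1
F2 | step 9 | methyl 2-diazo-2-[3-(benzyloxy)-2-{[3,4-bis(benzyloxy)benzyl]oxy}-6-(1,3-dioxolan-2-yl)phenyl]acetate | COC(=O)C(=[N+]=[N-])c1c(C2OCCO2)ccc(OCc2ccccc2)c1OCc1ccc(OCc2ccccc2)c(OCc2ccccc2)c1
F3 | step 9 | methyl (2S,3R)-7-(benzyloxy)-2-[3,4-bis(benzyloxy)phenyl]-4-(1,3-dioxolan-2-yl)-2,3-dihydrobenzofuran-3-carboxylate | COC(=O)[C@@H]1c2c(C3OCCO3)ccc(OCc3ccccc3)c2O[C@@H]1c1ccc(OCc2ccccc2)c(OCc2ccccc2)c1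
F4 | step 4 | methyl 2-[3-(benzyloxy)-2-(tert-butyldimethylsilyloxy)-6-(1,3-dioxolan-2-yl)phenyl]-2-oxoacetate | COC(=O)C(=O)c1c(C2OCCO2)ccc(OCc2ccccc2)c1O[Si](C)(C)C(C)(C)C
F5 | step 4 | methyl (±)-2-[3-(benzyloxy)-2-(tert-butyldimethylsilyloxy)-6-(1,3-dioxolan-2-yl)phenyl]-2-hydroxyacetate | COC(=O)C(O)c1c(C2OCCO2)ccc(OCc2ccccc2)c1O[Si](C)(C)C(C)(C)C
F6 | step 14 | methyl (2S,3S)-2-(3,4-dihydroxyphenyl)-4-(1,3-dioxolan-2-yl)-7-hydroxy-2,3-dihydrobenzofuran-3-carboxylate | COC(=O)[C@H]1c2c(C3OCCO3)ccc(O)c2O[C@@H]1c1ccc(O)c(O)c1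
F7 | step 14 | methyl (2S,3S)-2-(3,4-dihydroxyphenyl)-4-formyl-7-hydroxy-2,3-dihydrobenzofuran-3-carboxylate | COC(=O)[C@H]1c2c(C=O)ccc(O)c2O[C@@H]1c1ccc(O)c(O)c1
F8 | step 14 | 3-{[(2R)-1-(benzyloxy)-3-[3,4-bis(benzyloxy)phenyl]-1-oxopropan-2-yl]oxy}-3-oxopropanoic acid | OC(=O)CC(=O)O[C@H](Cc1ccc(OCc2ccccc2)c(OCc2ccccc2)c1)C(=O)OCc1ccccc1
F9 | step 14 | (2R)-2-[(carboxyacetyl)oxy]-3-(3,4-dihydroxyphenyl)propanoic acid | OC(=O)CC(=O)O[C@H](Cc1ccc(O)c(O)c1)C(=O)O
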